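**Plan**

- Retrosynthesis: after exchanging the oxidation levels at C31 and C16, the bicyclo[2.2.2]octane is cut at C12–C13 and C14–C16 in one operation. This gives hydrindene 27, which has the ring-B alkene C11=C12 and, on the lower face of ring C, a 2-methylacryloyl ketone on lactone carbon C30 (attached to C25) and the aldehyde C16 (attached to C18).
- The cis pair C16/C30 on the vicinal quaternary carbons C18/C25 comes from a temporary cyclopentenone (C16–C28–C30). This is cut back to a dienyne (Pauson–Khand), then to a dienyl triflate plus alkenyl boronate (C12–C25), then to a Robinson annulation (ring B).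
- Forward order: ring B (steps 4–5), saturated ring A (9), ring C with the temporary ring (13), ring-A unsaturation (15), cleavage to aldehyde and spiro γ-lactone (16), acylation (17–18), cage (20), redox adjustment (21–23).
- Stereochemistry: C9 from a catalytic asymmetric Michael addition; C22 by epoxidation anti to C2; C21 by inversion in a palladium/formate hydrogenolysis; C25 in the Pauson–Khand step; C18 from the cis ring fusion; C12, C14 and C30 from the tethered key step; C31 by hydride attack from the C13 side.

Key step: step 20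

Locants: atoms are called by their position in the target SMILES (C2 = CMe2, O4/C5 = ring-A lactone O and C=O, C7=C8, C9 = spiro carbon, C10, C11, C12, C13 = CH2 bridge, C14 = C(CH3), C16 = ketone, C18 = C(CH3), C20, C21 = CH, C22 = C(CH3)OH, C25, C26 = OCH2, C28 = γ-lactone C=O, C30, C31 = CHOH). Ring A = δ-lactone; ring B = C9/C10/C11/C12/C21/C22; ring C = C12/C21/C20/C18/C25.

Assumption: the quinidine-derived catalyst of step 4 is taken to give the (S)-adduct 8; if the sense is opposite, its quinine-derived pseudo-enantiomer is used.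

**Route**

Step 1
Reactants: 1 tert-butyldimethyl(prop-2-yn-1-yloxy)silane
Product: 2 2-[3-(tert-butyldimethylsilyloxy)prop-1-en-2-yl]-4,4,5,5-tetramethyl-1,3,2-dioxaborolane
Conditions: B2pin2, CuCl (cat.), 1,3-dimesitylimidazolinium chloride (cat.), NaOtBu (cat.), MeOH, THF, −50 °C to rt
Reagents that add atoms: bis(pinacolato)diboron, CC1(C)OB(OC1(C)C)B1OC(C)(C)C(C)(C)O1
Why: Copper-catalysed protoboration of a terminal alkyne; the N-aryl carbene ligand and the propargylic oxygen should direct boron to the internal carbon, giving the 1,1-disubstituted alkenyl boronate.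

Step 2
Reactants: 3 pent-4-ynoic acid; 4 N,O-dimethylhydroxylamine hydrochloride
Product: 5 N-methoxy-N-methylpent-4-ynamide
Conditions: 1,1′-carbonyldiimidazole, CH2Cl2, rt; then 4, rt
Reagents that add atoms: none
Why: Amide coupling through the acyl imidazole.

Step 3
Reactants: 5 N-methoxy-N-methylpent-4-ynamide
Product: 6 hept-1-en-6-yn-3-one
Conditions: vinylmagnesium bromide (2.2 equiv), THF, −78 to 0 °C; inverse quench into cold aq. HCl
Reagents that add atoms: vinylmagnesium bromide, C=C[Mg]Br
Why: Ketone synthesis from an N-methoxy-N-methylamide (the chelated tetrahedral intermediate stops at the ketone); the second equivalent covers the acetylenic proton and the acidic quench should prevent amine addition to the enone.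

Step 4
Reactants: 7 diethyl 2-acetylpentanedioate; 6 hept-1-en-6-yn-3-one
Product: 8 diethyl (2S)-2-acetyl-2-(3-oxohept-6-yn-1-yl)pentanedioate
Conditions: quinidine-derived 6′-hydroxy-9-O-(9-phenanthryl) cinchona catalyst (10 mol%), CH2Cl2, −20 °C
Reagents that add atoms: none
Why: Catalytic enantioselective Michael addition of an α-substituted β-keto ester to a vinyl ketone; the bifunctional base/hydrogen-bond catalyst should set quaternary C9, from which all other stereocentres are relayed.

Step 5
Reactants: 8 diethyl (2S)-2-acetyl-2-(3-oxohept-6-yn-1-yl)pentanedioate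
Product: 9 ethyl (1S)-1-(3-ethoxy-3-oxopropyl)-2-methyl-4-oxo-3-(prop-2-yn-1-yl)cyclohex-2-ene-1-carboxylate
Conditions: pyrrolidine, AcOH, toluene, 60 °C
Reagents that add atoms: none
Why: Intramolecular aldol condensation (second stage of a Robinson annulation): the enamine of the unhindered chain ketone should attack the acetyl carbonyl through C21 and close ring B as the enone; C9 is untouched.

Step 6
Reactants: 9 ethyl (1S)-1-(3-ethoxy-3-oxopropyl)-2-methyl-4-oxo-3-(prop-2-yn-1-yl)cyclohex-2-ene-1-carboxylate
Product: 10 ethyl (1R)-1-(3-ethoxy-3-oxopropyl)-2-methyl-3-(prop-2-yn-1-yl)-4-(trifluoromethylsulfonyloxy)cyclohexa-2,4-diene-1-carboxylate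
Conditions: LiHMDS (1.05 equiv), THF, −78 °C; then PhNTf2
Reagents that add atoms: N-phenylbis(trifluoromethanesulfonimide), O=S(=O)(N(c1ccccc1)S(=O)(=O)C(F)(F)F)C(F)(F)F
Why: Kinetic α′-deprotonation of the enone at C11 and O-sulfonylation should give the cross-conjugated dienyl triflate (the descriptor changes only through CIP priorities).

Step 7
Reactants: 10 dienyl triflate; 2 alkenyl boronate
Product: 11 ethyl (1R)-4-[3-(tert-butyldimethylsilyloxy)prop-1-en-2-yl]-1-(3-ethoxy-3-oxopropyl)-2-methyl-3-(prop-2-yn-1-yl)cyclohexa-2,4-diene-1-carboxylate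
Conditions: Pd(dppf)Cl2 (cat.), K3PO4, dioxane/H2O, 50 °C
Reagents that add atoms: none
Why: Suzuki–Miyaura coupling of an alkenyl triflate with an alkenyl boronate forms the C12–C25 bond; without copper the terminal alkyne should not couple.

Step 8
Reactants: 11 triene diester
Product: 12 3-[(1R)-4-[3-(tert-butyldimethylsilyloxy)prop-1-en-2-yl]-1-(ethoxycarbonyl)-2-methyl-3-(prop-2-yn-1-yl)cyclohexa-2,4-dien-1-yl]propanoic acid
Conditions: LiOH (1.1 equiv), THF/H2O, 0 °C to rt; dilute HCl work-up
Reagents that add atoms: lithium hydroxide, [Li+].[OH-]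
Why: Saponification; the primary propanoate ester should hydrolyse much faster than the ester on quaternary C9.

Step 9
Reactants: 12 mono-acid
Product: 14 (6R)-9-[3-(tert-butyldimethylsilyloxy)prop-1-en-2-yl]-1,1,7-trimethyl-8-(prop-2-yn-1-yl)-2-oxaspiro[5.5]undeca-7,9-dien-3-one, via hydroxy acid 13 (not isolated)
Conditions: CeCl3, MeMgBr (6 equiv), THF, −78 to 0 °C; aq. HCl work-up; then PPTS, toluene, 60 °C
Reagents that add atoms: methylmagnesium bromide, C[Mg]Br
Why: Double addition of the organocerium reagent to the hindered ester (the carboxylate is inert) builds C2, and acid-catalysed lactonisation of the δ-hydroxy acid closes ring A in saturated form.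

Step 10
Reactants: 14 spirolactone triene
Product: 15 C21–C22 epoxide of 14, oxirane oxygen on the face of ring B that carries C8 (anti to C2)
Conditions: mCPBA (1.05 equiv), NaHCO3, CH2Cl2, −20 °C
Reagents that add atoms: 3-chloroperbenzoic acid, OOC(=O)c1cccc(Cl)c1
Why: Peracid epoxidation should take the most electron-rich, tetrasubstituted C21=C22 bond; the CMe2–O carbon on spiro C9 stands perpendicular to this alkene to avoid allylic strain with the C22 methyl, so oxygen is delivered to the opposite face, which sets C22.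

Step 11
Reactants: 15 alkenyl oxirane
Product: 16 tertiary homoallylic alcohol (C22–OH cis to C8 and to the propargyl group on C21, H21 trans to the hydroxyl, C11=C12 retained)
Conditions: Pd2(dba)3·CHCl3 (cat.), PBu3, HCO2H, Et3N, dioxane, rt
Reagents that add atoms: none
Why: Palladium-catalysed formate hydrogenolysis of an alkenyl oxirane: zerovalent palladium ionises the allylic C21–O bond anti to oxygen and the palladium hydride delivers hydrogen from the metal face to the more substituted allyl terminus, so C21–H forms with inversion and the alkene stays at C11=C12.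

Step 12
Reactants: 16 tertiary alcohol
Product: 17 22-O-tert-butyldimethylsilyl ether of 16 (dienyne)
Conditions: TBSOTf, 2,6-lutidine, CH2Cl2, −78 to 0 °C
Reagents that add atoms: tert-butyldimethylsilyl trifluoromethanesulfonate, CC(C)(C)[Si](C)(C)OS(=O)(=O)C(F)(F)F
Why: Silylation of the tertiary alcohol, which would otherwise transacylate the ring-A lactone in the basic steps that follow.

Step 13
Reactants: 17 dienyne
Product: 18 tetracyclic enone: rings A, B and C plus a cyclopent-2-enone fused at C18–C25 (C18=C16–C28(=O)–C30), with C26H2OTBS on C25 cis to C22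
Conditions: Co2(CO)8, CH2Cl2, rt; then N-methylmorpholine N-oxide, 0 °C to rt
Reagents that add atoms: dicobalt octacarbonyl (source of CO), O=C=[Co](=C=O)(=C=O)(=C=O)[Co](=C=O)(=C=O)(=C=O)=C=O
Why: Intramolecular Pauson–Khand [2+2+1] of the 1,6-enyne closes ring C (C18–C25) and the temporary cyclopentenone; the cobalt cluster and the forming enone ring should take the face of C25 anti to the fully substituted C22 branch on C21, leaving C26 cis to C22.

Step 14
Reactants: 18 tetracyclic enone
Product: 19 enol triethylsilyl ether with C19 methyl on C18 (cis to C26) and the double bond fixed at C16=C28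
Conditions: Me2CuLi, Et3SiCl, THF, −78 to −30 °C; Et3N, then work-up
Reagents that add atoms: lithium dimethylcuprate, [Li+].C[Cu-]C; chlorotriethylsilane, CC[Si](CC)(CC)Cl
Why: Silyl-chloride-accelerated cuprate conjugate addition; only a cis-fused bicyclo[3.3.0]octane can form, so the methyl enters cis to C26, and trapping fixes the enolate regiochemistry for the later cleavage.

Step 15
Reactants: 19 enol silyl ether
Product: 21 C7=C8-dehydro derivative of 19 (ring A complete), via selenide 20 (not isolated)
Conditions: LDA, THF, −78 °C; PhSeBr; then NaIO4, NaHCO3, THF/H2O, 0 °C to rt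
Reagents that add atoms: none
Why: Selenenylation of the lactone enolate (the only enolisable position while the ketone is masked) and selenoxide syn-elimination introduce the ring-A double bond after the cuprate step, which an enoate would not have survived.

Step 16
Reactants: 21 unsaturated lactone enol silyl ether
Product: 23 C16 dimethyl acetal carrying the spiro γ-lactone C25/C26/O27/C28/C30, via aldehyde acid 22 (not isolated)
Conditions: O3 (1 equiv, Sudan red 7B indicator), CH2Cl2/MeOH, −78 °C; Me2S; then HC(OMe)3, camphorsulfonic acid, rt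
Reagents that add atoms: ozone, [O-][O+]=O; trimethyl orthoformate, COC(OC)OC
Why: Ozonolysis of the electron-rich enol silyl ether cleaves C16–C28 to the C16 aldehyde and C28 acid; the acid treatment then forms the acetal, removes the primary silyl ether and closes the γ-lactone, while the tertiary silyl ether and the electron-poor ring-A alkene should survive.

Step 17
Reactants: 23 acetal bis-lactone; 24 methacrolein
Product: 25 aldol adduct bearing 1-hydroxy-2-methylprop-2-en-1-yl on C30 (epimers at C30 and C31)
Conditions: LDA, THF, −78 °C; then 24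
Reagents that add atoms: none
Why: Aldol addition of the γ-lactone lithium enolate (ring A has no α-hydrogen) to the aldehyde carbon of methacrolein; the new centres need no control because one is oxidised and the other is labile.

Step 18
Reactants: 25 aldol adduct
Product: 26 β-keto lactone with 2-methylacryloyl on C30 (C16 still as acetal)
Conditions: Dess–Martin periodinane, NaHCO3, CH2Cl2, 0 °C to rt
Reagents that add atoms: none
Why: Dess–Martin oxidation of the allylic alcohol to the enone.

Step 19
Reactants: 26 β-keto lactone acetal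
Product: 27 aldehyde 27 (C11=C12 alkene, C16 aldehyde, 2-methylacryloyl β-keto lactone, 22-O-TBS)
Conditions: p-TsOH·H2O, acetone/H2O, 40 °C
Reagents that add atoms: water, O
Why: Acid hydrolysis of the dimethyl acetal frees the neopentyl aldehyde; enone, β-keto lactone and tertiary silyl ether should tolerate the mild acid.

Step 20
Reactants: 27 aldehyde 27
Product: 28 hexacyclic aldol product (C12–C13 and C14–C16 formed; C16 alcohol, C31 ketone, 22-O-TBS)
Conditions: Fe(acac)3, PhSiH3, EtOH/ethylene glycol, 0 °C to rt
Reagents that add atoms: none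
Why: An iron hydride from Fe(acac)3 and phenylsilane transfers a hydrogen atom to C11 of the C11=C12 alkene, the tertiary C12 radical adds 6-endo-trig to the unsubstituted terminus C13 of the 2-methylacryloyl ketone, and the α-keto radical at C14 is reduced to an iron enolate that adds to the C16 aldehyde (6-exo-trig aldol), which closes both six-membered rings of the bicyclo[2.2.2]octane. The closest known reaction type is the hydrogen-atom-transfer-initiated Giese addition with aldol termination (radical–polar crossover annulation), run here fully intramolecularly. C12 is set because the acceptor hangs from C30 on the lower face of ring C, so the new bond can only form cis to C30 and to H21; C14 is set because only one enolate face reaches C16 on that same face of C18; C30 is a labile β-keto lactone centre and is funnelled into the one epimer that can bridge; the C16 carbinol centre is removed in step 21. The step needs hydrogen-atom transfer to the electron-rich alkene and not to the enone or the ring-A enoate, which the polarity preference of the metal hydride should provide, and 6-endo instead of 5-exo attack, which the polarity match of the nucleophilic radical with the unsubstituted β-carbon should provide; attack on the ring-A enoate would need a bicyclo[2.2.1] boat transition state.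

Step 21
Reactants: 28 hexacyclic aldol product
Product: 29 16,31-diketone (22-O-TBS)
Conditions: Dess–Martin periodinane, NaHCO3, CH2Cl2, rt
Reagents that add atoms: none
Why: Dess–Martin oxidation of the hindered secondary C16 alcohol; the 1,3-diketone cannot enolise across quaternary C14.

Step 22
Reactants: 29 diketone
Product: 30 22-O-tert-butyldimethylsilyl ether of the target
Conditions: NaBH4, CeCl3·7H2O, MeOH/THF, −40 °C
Reagents that add atoms: none
Why: Luche reduction (1,2-selective, sparing the enoate) of the more accessible C31 ketone, C16 being flanked by two quaternary carbons; hydride should enter from the face turned to the C13 methylene bridge, away from the lactone carbonyl on C30, which places the hydroxyl on the C16 side as in the target.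

Step 23
Reactants: 30 silyl ether
Product: 31 target CNP0360620.2
Conditions: HF·pyridine, THF, 0 °C to rt
Reagents that add atoms: none
Why: Fluoride cleavage of the tertiary silyl ether under non-basic conditions, which avoids retro-aldol opening of the β-hydroxy ketone.

**Compound list**

1 | tert-butyldimethyl(prop-2-yn-1-yloxy)silane | C#CCO[Si](C)(C)C(C)(C)C | starting material
2 | 2-[3-(tert-butyldimethylsilyloxy)prop-1-en-2-yl]-4,4,5,5-tetramethyl-1,3,2-dioxaborolane | C=C(CO[Si](C)(C)C(C)(C)C)B1OC(C)(C)C(C)(C)O1 | intermediate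
3 | pent-4-ynoic acid | C#CCCC(=O)O | starting material
4 | N,O-dimethylhydroxylamine hydrochloride | CNOC.Cl | starting material
5 | N-methoxy-N-methylpent-4-ynamide | C#CCCC(=O)N(C)OC | intermediate
6 | hept-1-en-6-yn-3-one | C=CC(=O)CCC#C | intermediate
7 | diethyl 2-acetylpentanedioate | CCOC(=O)CCC(C(C)=O)C(=O)OCC | starting material
8 | diethyl (2S)-2-acetyl-2-(3-oxohept-6-yn-1-yl)pentanedioate | CCOC(=O)CC[C@@](C(C)=O)(C(=O)OCC)CCC(=O)CCC#C | intermediate
9 | ethyl (1S)-1-(3-ethoxy-3-oxopropyl)-2-methyl-4-oxo-3-(prop-2-yn-1-yl)cyclohex-2-ene-1-carboxylate | CCOC(=O)CC[C@@]1(C(=O)OCC)CCC(=O)C(CC#C)=C1C | intermediate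
10 | ethyl (1R)-1-(3-ethoxy-3-oxopropyl)-2-methyl-3-(prop-2-yn-1-yl)-4-(trifluoromethylsulfonyloxy)cyclohexa-2,4-diene-1-carboxylate | CCOC(=O)CC[C@@]1(C(=O)OCC)CC=C(OS(=O)(=O)C(F)(F)F)C(CC#C)=C1C | intermediate
11 | ethyl (1R)-4-[3-(tert-butyldimethylsilyloxy)prop-1-en-2-yl]-1-(3-ethoxy-3-oxopropyl)-2-methyl-3-(prop-2-yn-1-yl)cyclohexa-2,4-diene-1-carboxylate | CCOC(=O)CC[C@@]1(C(=O)OCC)CC=C(C(=C)CO[Si](C)(C)C(C)(C)C)C(CC#C)=C1C | intermediate
12 | 3-[(1R)-4-[3-(tert-butyldimethylsilyloxy)prop-1-en-2-yl]-1-(ethoxycarbonyl)-2-methyl-3-(prop-2-yn-1-yl)cyclohexa-2,4-dien-1-yl]propanoic acid | OC(=O)CC[C@@]1(C(=O)OCC)CC=C(C(=C)CO[Si](C)(C)C(C)(C)C)C(CC#C)=C1C | intermediate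
13 | 3-[(1R)-4-[3-(tert-butyldimethylsilyloxy)prop-1-en-2-yl]-1-(2-hydroxypropan-2-yl)-2-methyl-3-(prop-2-yn-1-yl)cyclohexa-2,4-dien-1-yl]propanoic acid | OC(=O)CC[C@@]1(C(C)(C)O)CC=C(C(=C)CO[Si](C)(C)C(C)(C)C)C(CC#C)=C1C | intermediate (not isolated)
14 | (6R)-9-[3-(tert-butyldimethylsilyloxy)prop-1-en-2-yl]-1,1,7-trimethyl-8-(prop-2-yn-1-yl)-2-oxaspiro[5.5]undeca-7,9-dien-3-one | CC1(C)OC(=O)CC[C@]12CC=C(C(=C)CO[Si](C)(C)C(C)(C)C)C(CC#C)=C2C | intermediate
15 | C21–C22 epoxide of 14 (oxirane O cis to C8, anti to C2) | CC1(C)OC(=O)CC[C@]12CC=C(C(=C)CO[Si](C)(C)C(C)(C)C)[C@@]3(CC#C)O[C@@]23C | intermediate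
16 | tertiary homoallylic alcohol (C22–OH cis to C8 and to the propargyl group, H21 trans to OH) | CC1(C)OC(=O)CC[C@]12CC=C(C(=C)CO[Si](C)(C)C(C)(C)C)[C@@H](CC#C)[C@@]2(C)O | intermediate
17 | 22-O-TBS ether of 16 (dienyne) | CC1(C)OC(=O)CC[C@]12CC=C(C(=C)CO[Si](C)(C)C(C)(C)C)[C@@H](CC#C)[C@@]2(C)O[Si](C)(C)C(C)(C)C | intermediate
18 | tetracyclic enone (rings A, B, C and temporary cyclopentenone C18=C16–C28(=O)–C30; C26 cis to C22) | CC1(C)OC(=O)CC[C@]12CC=C3[C@@H](CC4=CC(=O)C[C@@]34CO[Si](C)(C)C(C)(C)C)[C@@]2(C)O[Si](C)(C)C(C)(C)C | intermediate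
19 | enol triethylsilyl ether (C19 methyl on C18 cis to C26; C16=C28–OSiEt3) | CC1(C)OC(=O)CC[C@]12CC=C3[C@@H](C[C@@]4(C)C=C(O[Si](CC)(CC)CC)C[C@@]34CO[Si](C)(C)C(C)(C)C)[C@@]2(C)O[Si](C)(C)C(C)(C)C | intermediate
20 | 7-(phenylselanyl) derivative of 19 (C7 epimers) | CC1(C)OC(=O)C([Se]c5ccccc5)C[C@]12CC=C3[C@@H](C[C@@]4(C)C=C(O[Si](CC)(CC)CC)C[C@@]34CO[Si](C)(C)C(C)(C)C)[C@@]2(C)O[Si](C)(C)C(C)(C)C | intermediate (not isolated)
21 | 7,8-didehydro derivative of 19 (ring A = 6,6-dimethyl-5,6-dihydropyran-2-one) | CC1(C)OC(=O)C=C[C@]12CC=C3[C@@H](C[C@@]4(C)C=C(O[Si](CC)(CC)CC)C[C@@]34CO[Si](C)(C)C(C)(C)C)[C@@]2(C)O[Si](C)(C)C(C)(C)C | intermediate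
22 | aldehyde acid (C18: CH3 and CHO; C25: CH2CO2H and CH2OTBS) | CC1(C)OC(=O)C=C[C@]12CC=C3[C@@H](C[C@@](C)(C=O)[C@]3(CC(=O)O)CO[Si](C)(C)C(C)(C)C)[C@@]2(C)O[Si](C)(C)C(C)(C)C | intermediate (not isolated)
23 | C16 dimethyl acetal with spiro γ-lactone C25/C26/O27/C28/C30 | CC1(C)OC(=O)C=C[C@]12CC=C3[C@@H](C[C@@](C)(C(OC)OC)[C@]34COC(=O)C4)[C@@]2(C)O[Si](C)(C)C(C)(C)C | intermediate
24 | methacrolein (2-methylprop-2-enal) | CC(=C)C=O | starting material
25 | aldol adduct, 1-hydroxy-2-methylprop-2-en-1-yl on C30 (epimers at C30 and C31) | CC1(C)OC(=O)C=C[C@]12CC=C3[C@@H](C[C@@](C)(C(OC)OC)[C@]34COC(=O)C4C(O)C(C)=C)[C@@]2(C)O[Si](C)(C)C(C)(C)C | intermediate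
26 | β-keto lactone acetal, 2-methylacryloyl on C30 (C30 labile) | CC1(C)OC(=O)C=C[C@]12CC=C3[C@@H](C[C@@](C)(C(OC)OC)[C@]34COC(=O)C4C(=O)C(C)=C)[C@@]2(C)O[Si](C)(C)C(C)(C)C | intermediate
27 | aldehyde 27, substrate of the key step (C30 labile) | CC1(C)OC(=O)C=C[C@]12CC=C3[C@@H](C[C@@](C)(C=O)[C@]34COC(=O)C4C(=O)C(C)=C)[C@@]2(C)O[Si](C)(C)C(C)(C)C | intermediate
28 | hexacyclic aldol product (C16–OH either epimer, C31 ketone, 22-O-TBS) | CC1(C)OC(=O)C=C[C@]12CC[C@]13C[C@]4(C)C(O)[C@](C)(C[C@H]1[C@@]2(C)O[Si](C)(C)C(C)(C)C)[C@]31COC(=O)[C@H]1C4=O | intermediate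
29 | 16,31-diketone (22-O-TBS) | CC1(C)OC(=O)C=C[C@]12CC[C@]13C[C@]4(C)C(=O)[C@](C)(C[C@H]1[C@@]2(C)O[Si](C)(C)C(C)(C)C)[C@]31COC(=O)[C@H]1C4=O | intermediate
30 | 22-O-TBS ether of the target | CC1(C)OC(=O)C=C[C@]12CC[C@]13C[C@]4(C)C(=O)[C@](C)(C[C@H]1[C@@]2(C)O[Si](C)(C)C(C)(C)C)[C@]31COC(=O)[C@H]1[C@H]4O | intermediate
31 | CNP0360620.2 | CC1(C)OC(=O)C=C[C@]12CC[C@]13C[C@]4(C)C(=O)[C@](C)(C[C@H]1[C@@]2(C)O)[C@]31COC(=O)[C@H]1[C@H]4O | target

**Step count and risks**

Total step count: 23. Longest linear sequence: 22 steps (steps 2–23, from pent-4-ynoic acid); step 1 is a one-step branch.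

Steps most likely to fail:

Step 20. The iron enolate formed after the radical addition may be protonated by the alcohol solvent, or the aldehyde may be reduced by the silane, before the aldol closure; only the C12–C13 bond would then form. The fallback makes the two bonds in separate operations and sets out from 27. A reductive hydrogen-atom-transfer cyclisation under protic conditions (Mn(dpm)3, PhSiH3, i-PrOH, rt) should give the tricyclic keto aldehyde F1. The dianion of its β-keto lactone (LDA, 2.2 equiv, THF, −78 to −20 °C), whose more basic terminus is C14, should then add to the C16 aldehyde. This gives 28, where the route is rejoined.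

Step 14. Methyl transfer to the β,β-disubstituted enone carbon C18, which is flanked by quaternary C25, may be too slow, so that enolisation or 1,2-addition takes over. The fallback sets out from 18 and installs the methyl through a cyclopropane. Luche reduction (NaBH4, CeCl3, MeOH) should give the allylic alcohol F2. Hydroxyl-assisted Simmons–Smith cyclopropanation (Et2Zn, CH2I2, CH2Cl2) should give the cyclopropyl carbinol F3, the methylene being forced onto the face of C26 by the ring fusion. Dess–Martin oxidation should give the cyclopropyl ketone F4. Reductive cleavage of the exocyclic cyclopropane bond (SmI2, HMPA, THF, −78 °C) and trapping of the enolate with Et3SiCl should give 19, where the route is rejoined.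

Step 16. Over-oxidation: ozone may also cleave the trisubstituted C11=C12 bond that the key step needs. The fallback sets out from 21 and replaces ozonolysis by epoxidation and acyloin cleavage. Rubottom oxidation of the enol silyl ether (mCPBA, NaHCO3, CH2Cl2, −40 °C), which should discriminate far better between an enol ether and a hindered alkene, should give the α-silyloxy ketone F5. Periodic acid (H5IO6, THF/H2O) should cleave its C16–C28 bond to the aldehyde acid 22, which is taken on to 23 by the orthoformate/acid treatment of step 16.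

Further compounds
F1 | step 20 | tricyclic keto aldehyde (C12–C13 formed, C14–H, C16 aldehyde free; C14 and C30 epimers) | CC1(C)OC(=O)C=C[C@]12CC[C@]13CC(C)C(=O)C4C(=O)OC[C@@]34[C@](C)(C=O)C[C@H]1[C@@]2(C)O[Si](C)(C)C(C)(C)C
F2 | step 14 | allylic alcohol from 18 (C28–OH, epimers) | CC1(C)OC(=O)CC[C@]12CC=C3[C@@H](CC4=CC(O)C[C@@]34CO[Si](C)(C)C(C)(C)C)[C@@]2(C)O[Si](C)(C)C(C)(C)C
F3 | step 14 | cyclopropyl carbinol (CH2 bridging C16 and C18, cis to C26) | CC1(C)OC(=O)CC[C@]12CC=C3[C@@H](C[C@]45C[C@@H]5C(O)C[C@@]34CO[Si](C)(C)C(C)(C)C)[C@@]2(C)O[Si](C)(C)C(C)(C)C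
F4 | step 14 | cyclopropyl ketone | CC1(C)OC(=O)CC[C@]12CC=C3[C@@H](C[C@]45C[C@@H]5C(=O)C[C@@]34CO[Si](C)(C)C(C)(C)C)[C@@]2(C)O[Si](C)(C)C(C)(C)C
F5 | step 16 | α-triethylsilyloxy ketone (C16–OSiEt3, C28 ketone) | CC1(C)OC(=O)C=C[C@]12CC=C3[C@@H](C[C@@]4(C)C(O[Si](CC)(CC)CC)C(=O)C[C@@]34CO[Si](C)(C)C(C)(C)C)[C@@]2(C)O[Si](C)(C)C(C)(C)C
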